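## Retrosynthetic overview

1. Octahydroazulene numbering: C1 carries the angelate, C3 the carbinol, C4 the anisate, C3a/C8a are the ring fusion. Both esters go on last; the 4α-carbinol comes from hydroxyl-directed reduction of C4 ketone 17; the seven-membered ring is closed last by ring-closing metathesis (C6=C7) of cyclopentane 16.
2. The cyclopentane (C1, C2, C3, C3a, C8a) is made in one operation by a Lewis-acid formal (3+2) cycloaddition that forms C1–C2 and C3–C3a. The three-carbon unit C1–C8a–C3a is donor–acceptor cyclopropane 7; the two-carbon unit C2–C3 is enol silane 10 of 3-methylbutan-2-one.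
3. Enabling feature: C1 bears oxygen (donor) and C3a is α to the oxidised C4 (acceptor), 1,3-related across quaternary C8a. The C8a methyl and C4 are cis on the five-membered ring, so both are tied into a temporary γ-lactone (C8a–CH2–O–C4(=O)) that fixes C3a relative to C8a. The lactone is later opened, its CH2O deoxygenated to the angular methyl, and its carbonyl carbon kept as C4.
4. 7 comes from an enantioselective intramolecular cyclopropanation of allylic diazoacetate 6, which sets C8a. Ring order: lactone/cyclopropane, then cyclopentane, then cycloheptene.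

Key step: step 6

Remark: the catalyst enantiomer that gives the required sense of asymmetric induction in step 4 is chosen by trial.

## Route

Step 1
Reactants: 1 methyl pent-4-enoate
Product: 3 methyl (2E)-2-{[(naphthalen-2-yl)methoxy]methylidene}pent-4-enoate, via sodium formyl-ester enolate 2 (not isolated)
Conditions: HCO2Me, NaH, THF, 0 °C → rt; then DMF, 2-(bromomethyl)naphthalene, rt
Reagents that add atoms: methyl formate (COC=O); 2-(bromomethyl)naphthalene (BrCc1ccc2ccccc2c1)
Why: Crossed Claisen formylation gives the sodium enolate, whose formyl oxygen (the carbon terminus is fully substituted) is alkylated in DMF (O-alkylation of an ambident enolate) to the β-alkoxyacrylate, the E isomer (ether oxygen trans to the ester) being the thermodynamically preferred geometry.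

Step 2
Reactants: 3 methyl (2E)-2-{[(naphthalen-2-yl)methoxy]methylidene}pent-4-enoate
Product: 4 (2E)-2-{[(naphthalen-2-yl)methoxy]methylidene}pent-4-en-1-ol
Conditions: i-Bu2AlH (2.2 equiv), CH2Cl2, −78 °C; aq. potassium sodium tartrate (KNaC4H4O6) work-up
Reagents that add atoms: none
Why: 1,2-Reduction of the ester by the aluminium hydride should give the allylic alcohol without touching the enol ether, its E geometry or the remote alkene, and the basic work-up protects the acid-labile product.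

Step 3
Reactants: 4 (2E)-2-{[(naphthalen-2-yl)methoxy]methylidene}pent-4-en-1-ol
Product: 6 (2E)-2-{[(naphthalen-2-yl)methoxy]methylidene}pent-4-en-1-yl diazoacetate, via bromoacetate 5 (not isolated)
Conditions: BrCH2COBr, NaHCO3, MeCN, 0 °C; then TsNHNHTs, DBU, THF, 0 °C
Reagents that add atoms: bromoacetyl bromide (BrCC(Br)=O); N,N'-ditosylhydrazine (Cc1ccc(cc1)S(=O)(=O)NNS(=O)(=O)c1ccc(C)cc1)
Why: O-Acylation followed by the Fukuyama diazoacetate synthesis (N-alkylation of ditosylhydrazine by the bromoacetate, then double base-induced loss of sulfinate) runs under basic conditions that the acid-labile enol ether should tolerate.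

Step 4
Reactants: 6 (2E)-2-{[(naphthalen-2-yl)methoxy]methylidene}pent-4-en-1-yl diazoacetate
Product: 7 (1R,5R,6S)-6-[(naphthalen-2-yl)methoxy]-5-(prop-2-en-1-yl)-3-oxabicyclo[3.1.0]hexan-2-one
Conditions: Rh2(MPPIM)4 (dirhodium tetrakis[methyl 2-oxo-1-(3-phenylpropanoyl)imidazolidine-4-carboxylate], 1 mol%, the one antipode that delivers 7), CH2Cl2, 40 °C, slow addition of 6
Reagents that add atoms: none
Why: Doyle intramolecular cyclopropanation: the dirhodium carbenoid should add to the proximal electron-rich enol ether (five-membered lactone) rather than to the remote allyl alkene, the stereospecific syn addition carries the E geometry into the exo ether at C6 (cis to the allyl group), and the chiral carboxamidate ligands fix the absolute configuration of quaternary C5 and of C1.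

Step 5
Reactants: 8 3-methylbutan-2-one
Product: 10 trimethyl[(3-methylbut-1-en-2-yl)oxy]silane, via lithium enolate 9 (not isolated)
Conditions: LiN(i-Pr)2, THF, −78 °C; then Me3SiCl, −78 °C → rt
Reagents that add atoms: chlorotrimethylsilane (C[Si](C)(C)Cl)
Why: Kinetic deprotonation at the less hindered methyl group and O-silylation should give the less substituted enol silane.

Step 6
Reactants: 7 (1R,5R,6S)-6-[(naphthalen-2-yl)methoxy]-5-(prop-2-en-1-yl)-3-oxabicyclo[3.1.0]hexan-2-one; 10 trimethyl[(3-methylbut-1-en-2-yl)oxy]silane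
Product: 11 (3aR,4R,6R,6aR)-4-[(naphthalen-2-yl)methoxy]-6-(propan-2-yl)-3a-(prop-2-en-1-yl)-6-[(trimethylsilyl)oxy]hexahydro-1H-cyclopenta[c]furan-1-one
Conditions: 10 (2 equiv), Me3SiOTf (0.2 equiv), CH2Cl2, −78 → −40 °C; Et3N quench
Reagents that add atoms: none
Why: Me3SiOTf silylates the lactone carbonyl of 7 and the C1–C6 cyclopropane bond, flanked by the ether donor and the acyl acceptor, opens to an oxocarbenium ion held next to a cyclic silyl ketene acetal; the terminal carbon of 10 adds to the oxocarbenium carbon (first C–C bond) and the resulting silyloxocarbenium ion is trapped by the ketene acetal carbon (second C–C bond), which returns Me3Si+ to the cycle. The closest known reaction type is the Lewis-acid-mediated formal (3+2) cycloaddition of 2-alkoxycyclopropyl carbonyl compounds (donor–acceptor cyclopropanes) with silyl enol ethers. The one ring that is closed, the cyclopentane, closes by an intramolecular Mukaiyama aldol addition in the 5-(enolexo)-exo-trig mode. C6a is dictated by C3a because a cyclopentane can only be cis-fused to the γ-lactone (lactone carbonyl cis to the lactone CH2, trans to the allyl group); at C6 the isopropyl group should take the convex face of the emerging cis-bicyclo[3.3.0]octane, leaving the silyloxy group cis to the lactone carbonyl; C4 should be set by attack of 10 anti to the breaking C1–C6 bond (inversion at the donor carbon), which turns the exo ether of 7 into the ether cis to the lactone ring. The step needs cleavage of the donor–acceptor bond only (secured by the push–pull substitution and the fixed overlap of that bond with the lactone carbonyl) and capture of the oxocarbenium ion by 10 faster than bond rotation, Prins attack by the allyl group or loss of the naphthylmethyl cation (secured by the strongly nucleophilic enol silane in excess at −78 °C and by the acid-stable naphthylmethyl ether).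

Step 7
Reactants: 11 (3aR,4R,6R,6aR)-4-[(naphthalen-2-yl)methoxy]-6-(propan-2-yl)-3a-(prop-2-en-1-yl)-6-[(trimethylsilyl)oxy]hexahydro-1H-cyclopenta[c]furan-1-one
Product: 12 (1R,2R,3R,5R)-2-(hydroxymethyl)-N-methoxy-N-methyl-3-[(naphthalen-2-yl)methoxy]-5-(propan-2-yl)-2-(prop-2-en-1-yl)-5-[(trimethylsilyl)oxy]cyclopentane-1-carboxamide
Conditions: MeNH(OMe)·HCl, AlMe3, CH2Cl2, 0 °C → rt
Reagents that add atoms: N,O-dimethylhydroxylamine hydrochloride (CNOC.Cl)
Why: Weinreb aminolysis of the lactone by the aluminium amide should give the N-methoxy-N-methylamide and free the neopentyl hydroxymethyl group without touching any stereocenter.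

Step 8
Reactants: 12 (1R,2R,3R,5R)-2-(hydroxymethyl)-N-methoxy-N-methyl-3-[(naphthalen-2-yl)methoxy]-5-(propan-2-yl)-2-(prop-2-en-1-yl)-5-[(trimethylsilyl)oxy]cyclopentane-1-carboxamide
Product: 13 O-{[(1R,2R,3R,5R)-1-[methoxy(methyl)carbamoyl]-3-[(naphthalen-2-yl)methoxy]-5-(propan-2-yl)-2-(prop-2-en-1-yl)-5-[(trimethylsilyl)oxy]cyclopent-2-yl]methyl} O-phenyl carbonothioate (cyclopentane numbered as in 12)
Conditions: PhOC(S)Cl, pyridine, DMAP (cat.), CH2Cl2, 0 °C → rt
Reagents that add atoms: O-phenyl chlorothionoformate (S=C(Cl)Oc1ccccc1)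
Why: Acylation of the only free (primary) hydroxyl group gives the thionocarbonate needed for a Barton–McCombie deoxygenation and at once blocks re-lactonisation.

Step 9
Reactants: 13 O-phenyl thionocarbonate of 12
Product: 14 (1R,2R,3R,5R)-N-methoxy-N,2-dimethyl-3-[(naphthalen-2-yl)methoxy]-5-(propan-2-yl)-2-(prop-2-en-1-yl)-5-[(trimethylsilyl)oxy]cyclopentane-1-carboxamide
Conditions: Bu3SnH, AIBN (cat.), toluene, 110 °C
Reagents that add atoms: none
Why: Barton–McCombie deoxygenation: stannyl radical addition to the thiocarbonyl group and β-scission release the primary radical, which Bu3SnH reduces to the angular methyl group; the pent-4-enyl arrangement of the allyl group has only 4-exo or 5-endo cyclisation modes and should not interfere.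

Step 10
Reactants: 14 (1R,2R,3R,5R)-N-methoxy-N,2-dimethyl-3-[(naphthalen-2-yl)methoxy]-5-(propan-2-yl)-2-(prop-2-en-1-yl)-5-[(trimethylsilyl)oxy]cyclopentane-1-carboxamide
Product: 16 1-[(1R,2R,3R,5R)-5-hydroxy-2-methyl-3-[(naphthalen-2-yl)methoxy]-5-(propan-2-yl)-2-(prop-2-en-1-yl)cyclopentyl]-3-methylbut-3-en-1-one, via silyl-protected ketone 15 (not isolated)
Conditions: CH2=C(CH3)CH2MgCl (3 equiv), THF, −78 → 0 °C; then 1 M aq. HCl, 0 °C
Reagents that add atoms: 2-methylallylmagnesium chloride (C=C(C)C[Mg]Cl)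
Why: The chelated tetrahedral adduct of the Weinreb amide should stop the allylic Grignard reagent at single addition, and the cold acidic quench releases the β,γ-unsaturated ketone and cleaves the labile tertiary trimethylsilyl ether; the ring carbon α to the ketone already has the favoured configuration, trans to the isopropyl and allyl groups.

Step 11
Reactants: 16 1-[(1R,2R,3R,5R)-5-hydroxy-2-methyl-3-[(naphthalen-2-yl)methoxy]-5-(propan-2-yl)-2-(prop-2-en-1-yl)cyclopentyl]-3-methylbut-3-en-1-one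
Product: 17 (1R,3R,3aR,8aR)-3-hydroxy-6,8a-dimethyl-1-[(naphthalen-2-yl)methoxy]-3-(propan-2-yl)-2,3,3a,5,8,8a-hexahydroazulen-4(1H)-one
Conditions: second-generation Grubbs catalyst RuCl2(=CHPh)(PCy3)(H2IMes) (5 mol%), 1,4-benzoquinone (10 mol%), CH2Cl2 (2 mM), 40 °C
Reagents that add atoms: none
Why: Ring-closing metathesis between the allyl group and the 1,1-disubstituted methallyl alkene should close the seven-membered ring with the trisubstituted C6=C7 alkene; the two arms are trans on the cyclopentane, so the trans ring fusion is preset, and benzoquinone suppresses hydride-mediated migration of the β,γ-alkene.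

Step 12
Reactants: 17 (1R,3R,3aR,8aR)-3-hydroxy-6,8a-dimethyl-1-[(naphthalen-2-yl)methoxy]-3-(propan-2-yl)-2,3,3a,5,8,8a-hexahydroazulen-4(1H)-one
Product: 18 (1R,3R,3aS,4S,8aR)-6,8a-dimethyl-1-[(naphthalen-2-yl)methoxy]-3-(propan-2-yl)-1,2,3,3a,4,5,8,8a-octahydroazulene-3,4-diol
Conditions: Me4NBH(OAc)3, MeCN/AcOH (1:1), −30 → 0 °C
Reagents that add atoms: none
Why: Evans–Saksena reduction: the tertiary C3 hydroxyl group exchanges onto boron and delivers hydride intramolecularly to the face of the C4 ketone on which it lies (β), so the new C4 hydroxyl group should be α (4S), anti to the directing group.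

Step 13
Reactants: 18 (1R,3R,3aS,4S,8aR)-6,8a-dimethyl-1-[(naphthalen-2-yl)methoxy]-3-(propan-2-yl)-1,2,3,3a,4,5,8,8a-octahydroazulene-3,4-diol
Product: 19 (1R,3R,3aS,4S,8aR)-3-hydroxy-6,8a-dimethyl-1-[(naphthalen-2-yl)methoxy]-3-(propan-2-yl)-1,2,3,3a,4,5,8,8a-octahydroazulen-4-yl 4-methoxybenzoate
Conditions: 4-MeOC6H4COCl, Et3N, DMAP (cat.), CH2Cl2, 0 °C → rt
Reagents that add atoms: 4-methoxybenzoyl chloride (COc1ccc(cc1)C(Cl)=O)
Why: DMAP-catalysed acylation should esterify the secondary C4 hydroxyl group only, the tertiary C3 hydroxyl group being unreactive under these conditions.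

Step 14
Reactants: 19 (1R,3R,3aS,4S,8aR)-3-hydroxy-6,8a-dimethyl-1-[(naphthalen-2-yl)methoxy]-3-(propan-2-yl)-1,2,3,3a,4,5,8,8a-octahydroazulen-4-yl 4-methoxybenzoate
Product: 20 (1R,3R,3aS,4S,8aR)-1,3-dihydroxy-6,8a-dimethyl-3-(propan-2-yl)-1,2,3,3a,4,5,8,8a-octahydroazulen-4-yl 4-methoxybenzoate
Conditions: DDQ, CH2Cl2/pH 7 buffer (10:1), 0 °C → rt
Reagents that add atoms: none
Why: Oxidative cleavage of the electron-rich naphthylmethyl ether by DDQ in wet CH2Cl2 (hydride abstraction, then hydrolysis of the oxocarbenium ion) should leave the anisate ester, the alkene and the tertiary alcohol untouched.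

Step 15
Reactants: 20 (1R,3R,3aS,4S,8aR)-1,3-dihydroxy-6,8a-dimethyl-3-(propan-2-yl)-1,2,3,3a,4,5,8,8a-octahydroazulen-4-yl 4-methoxybenzoate
Product: 21 (1R,3R,3aS,4S,8aR)-3-hydroxy-4-[(4-methoxybenzoyl)oxy]-6,8a-dimethyl-3-(propan-2-yl)-1,2,3,3a,4,5,8,8a-octahydroazulen-1-yl (2Z)-2-methylbut-2-enoate
Conditions: angelic acid, 2,4,6-Cl3C6H2COCl, Et3N, toluene, rt; then 20, toluene, 80 °C
Reagents that add atoms: angelic acid, (2Z)-2-methylbut-2-enoic acid (C/C=C(/C)C(=O)O)
Why: Yamaguchi esterification: the mixed anhydride acylates the hindered secondary C1 hydroxyl group without a nucleophilic catalyst, conditions under which angelates are installed with retention of the Z geometry, and the tertiary hydroxyl group stays free.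

## Compound list

1 | methyl pent-4-enoate | C=CCCC(=O)OC | starting material
2 | sodium 2-(methoxycarbonyl)penta-1,4-dien-1-olate | [Na+].[O-]C=C(CC=C)C(=O)OC | intermediate
3 | methyl (2E)-2-{[(naphthalen-2-yl)methoxy]methylidene}pent-4-enoate | COC(=O)/C(CC=C)=C/OCc1ccc2ccccc2c1 | intermediate
4 | (2E)-2-{[(naphthalen-2-yl)methoxy]methylidene}pent-4-en-1-ol | OC/C(CC=C)=C/OCc1ccc2ccccc2c1 | intermediate
5 | (2E)-2-{[(naphthalen-2-yl)methoxy]methylidene}pent-4-en-1-yl bromoacetate | BrCC(=O)OC/C(CC=C)=C/OCc1ccc2ccccc2c1 | intermediate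
6 | (2E)-2-{[(naphthalen-2-yl)methoxy]methylidene}pent-4-en-1-yl diazoacetate | [N-]=[N+]=CC(=O)OC/C(CC=C)=C/OCc1ccc2ccccc2c1 | intermediate
7 | (1R,5R,6S)-6-[(naphthalen-2-yl)methoxy]-5-(prop-2-en-1-yl)-3-oxabicyclo[3.1.0]hexan-2-one (ether exo, cis to the allyl group) | C1OC(=O)[C@H]2[C@H](OCc3ccc4ccccc4c3)[C@@]12CC=C | intermediate
8 | 3-methylbutan-2-one | CC(=O)C(C)C | starting material
9 | lithium 3-methylbut-1-en-2-olate | [Li+].[O-]C(=C)C(C)C | intermediate
10 | trimethyl[(3-methylbut-1-en-2-yl)oxy]silane | C=C(O[Si](C)(C)C)C(C)C | intermediate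
11 | (3aR,4R,6R,6aR)-4-[(naphthalen-2-yl)methoxy]-6-(propan-2-yl)-3a-(prop-2-en-1-yl)-6-[(trimethylsilyl)oxy]hexahydro-1H-cyclopenta[c]furan-1-one | c1ccc2cc(CO[C@@H]3C[C@@](O[Si](C)(C)C)(C(C)C)[C@@H]4C(=O)OC[C@@]43CC=C)ccc2c1 | intermediate
12 | (1R,2R,3R,5R)-2-(hydroxymethyl)-N-methoxy-N-methyl-3-[(naphthalen-2-yl)methoxy]-5-(propan-2-yl)-2-(prop-2-en-1-yl)-5-[(trimethylsilyl)oxy]cyclopentane-1-carboxamide | c1ccc2cc(CO[C@@H]3C[C@@](O[Si](C)(C)C)(C(C)C)[C@H](C(=O)N(C)OC)[C@@]3(CO)CC=C)ccc2c1 | intermediate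
13 | O-phenyl thionocarbonate of the primary alcohol of 12 (same configuration) | c1ccc2cc(CO[C@@H]3C[C@@](O[Si](C)(C)C)(C(C)C)[C@H](C(=O)N(C)OC)[C@@]3(COC(=S)Oc4ccccc4)CC=C)ccc2c1 | intermediate
14 | (1R,2R,3R,5R)-N-methoxy-N,2-dimethyl-3-[(naphthalen-2-yl)methoxy]-5-(propan-2-yl)-2-(prop-2-en-1-yl)-5-[(trimethylsilyl)oxy]cyclopentane-1-carboxamide | c1ccc2cc(CO[C@@H]3C[C@@](O[Si](C)(C)C)(C(C)C)[C@H](C(=O)N(C)OC)[C@@]3(C)CC=C)ccc2c1 | intermediate
15 | 3-methyl-1-[(1R,2R,3R,5R)-2-methyl-3-[(naphthalen-2-yl)methoxy]-5-(propan-2-yl)-2-(prop-2-en-1-yl)-5-[(trimethylsilyl)oxy]cyclopentyl]but-3-en-1-one | c1ccc2cc(CO[C@@H]3C[C@@](O[Si](C)(C)C)(C(C)C)[C@H](C(=O)CC(C)=C)[C@@]3(C)CC=C)ccc2c1 | intermediate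
16 | 1-[(1R,2R,3R,5R)-5-hydroxy-2-methyl-3-[(naphthalen-2-yl)methoxy]-5-(propan-2-yl)-2-(prop-2-en-1-yl)cyclopentyl]-3-methylbut-3-en-1-one | c1ccc2cc(CO[C@@H]3C[C@@](O)(C(C)C)[C@H](C(=O)CC(C)=C)[C@@]3(C)CC=C)ccc2c1 | intermediate
17 | (1R,3R,3aR,8aR)-3-hydroxy-6,8a-dimethyl-1-[(naphthalen-2-yl)methoxy]-3-(propan-2-yl)-2,3,3a,5,8,8a-hexahydroazulen-4(1H)-one | c1ccc2cc(CO[C@@H]3C[C@@](O)(C(C)C)[C@@H]4C(=O)CC(C)=CC[C@]43C)ccc2c1 | intermediate
18 | (1R,3R,3aS,4S,8aR)-6,8a-dimethyl-1-[(naphthalen-2-yl)methoxy]-3-(propan-2-yl)-1,2,3,3a,4,5,8,8a-octahydroazulene-3,4-diol | c1ccc2cc(CO[C@@H]3C[C@@](O)(C(C)C)[C@@H]4[C@@H](O)CC(C)=CC[C@]43C)ccc2c1 | intermediate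
19 | (1R,3R,3aS,4S,8aR)-3-hydroxy-6,8a-dimethyl-1-[(naphthalen-2-yl)methoxy]-3-(propan-2-yl)-1,2,3,3a,4,5,8,8a-octahydroazulen-4-yl 4-methoxybenzoate | c1ccc2cc(CO[C@@H]3C[C@@](O)(C(C)C)[C@@H]4[C@@H](OC(=O)c5ccc(OC)cc5)CC(C)=CC[C@]43C)ccc2c1 | intermediate
20 | (1R,3R,3aS,4S,8aR)-1,3-dihydroxy-6,8a-dimethyl-3-(propan-2-yl)-1,2,3,3a,4,5,8,8a-octahydroazulen-4-yl 4-methoxybenzoate | O[C@@H]1C[C@@](O)(C(C)C)[C@@H]2[C@@H](OC(=O)c3ccc(OC)cc3)CC(C)=CC[C@]21C | intermediate
21 | (1R,3R,3aS,4S,8aR)-3-hydroxy-4-[(4-methoxybenzoyl)oxy]-6,8a-dimethyl-3-(propan-2-yl)-1,2,3,3a,4,5,8,8a-octahydroazulen-1-yl (2Z)-2-methylbut-2-enoate | C/C=C(/C)C(=O)O[C@@H]1C[C@@](O)(C(C)C)[C@@H]2[C@@H](OC(=O)c3ccc(OC)cc3)CC(C)=CC[C@]21C | target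

## Step count and risks

Total step count: 15. Longest linear sequence: 14 steps (steps 1–4 and 6–15; step 5 is the side branch to 10).

Steps most likely to fail:

Step 6 (key annulation). The process at risk is loss of stereocontrol at the ether-bearing carbon: with an alkoxy donor the ring-opened oxocarbenium ion may rotate before 10 captures it, so that inversion is eroded and the C4 epimer forms. The fallback sets C4 by substrate-controlled hydride delivery instead of in the annulation; it sets out from 7 and 10 and comes back at 11. The annulation is run unchanged and the epimeric ether (3aR,4S,6R,6aR)-4-[(naphthalen-2-yl)methoxy]-6-(propan-2-yl)-3a-(prop-2-en-1-yl)-6-[(trimethylsilyl)oxy]hexahydro-1H-cyclopenta[c]furan-1-one F1 is separated. DDQ in wet CH2Cl2 frees the alcohol (3aR,4S,6R,6aR)-4-hydroxy-6-(propan-2-yl)-3a-(prop-2-en-1-yl)-6-[(trimethylsilyl)oxy]hexahydro-1H-cyclopenta[c]furan-1-one F2. Dess–Martin periodinane gives the keto lactone (3aR,6R,6aR)-6-(propan-2-yl)-3a-(prop-2-en-1-yl)-6-[(trimethylsilyl)oxy]tetrahydro-1H-cyclopenta[c]furan-1,4(5H)-dione F3. NaBH4 in MeOH at −40 °C should deliver hydride to the convex face of the cis-fused bicycle and give the endo alcohol (3aR,4R,6R,6aR)-4-hydroxy-6-(propan-2-yl)-3a-(prop-2-en-1-yl)-6-[(trimethylsilyl)oxy]hexahydro-1H-cyclopenta[c]furan-1-one F4; this face selectivity is less certain than the rest of the sequence because the angular allyl group sits on the convex side. Etherification of F4 with (naphthalen-2-yl)methyl 2,2,2-trichloroacetimidate and catalytic Me3SiOTf at −40 °C re-forms 11.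

Step 4 (asymmetric cyclopropanation). The process at risk is insufficient enantio-induction by the carboxamidate catalyst on this trisubstituted enol ether, which has no close precedent. The fallback replaces asymmetric catalysis by resolution; it sets out from 6 and comes back at 7. Decomposition of 6 with achiral Rh2(OAc)4 (CH2Cl2, 40 °C, slow addition) gives the racemic lactone, that is 7 together with its antipode (1S,5S,6R)-6-[(naphthalen-2-yl)methoxy]-5-(prop-2-en-1-yl)-3-oxabicyclo[3.1.0]hexan-2-one F5. The two are separated by preparative chromatography on a chiral stationary phase and 7 is carried on.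

Step 9 (radical deoxygenation). The process at risk is slow fragmentation of the radical adduct of a primary, neopentyl thionocarbonate, so that the alcohol is regenerated or the thiocarbonyl group is merely reduced. The fallback is an ionic hydrazone reduction; it sets out from 12 and comes back at 14. Dess–Martin oxidation of 12 gives the aldehyde (1R,2S,3R,5R)-2-formyl-N-methoxy-N-methyl-3-[(naphthalen-2-yl)methoxy]-5-(propan-2-yl)-2-(prop-2-en-1-yl)-5-[(trimethylsilyl)oxy]cyclopentane-1-carboxamide F6. Condensation with TsNHNH2 in MeOH gives the tosylhydrazone (1R,2R,3R,5R)-N-methoxy-N-methyl-2-{(E)-[2-(4-methylbenzenesulfonyl)hydrazinylidene]methyl}-3-[(naphthalen-2-yl)methoxy]-5-(propan-2-yl)-2-(prop-2-en-1-yl)-5-[(trimethylsilyl)oxy]cyclopentane-1-carboxamide F7. Reduction with catecholborane at 0 °C, then NaOAc·3H2O in refluxing CHCl3, expels sulfinate and dinitrogen and leaves the methyl group of 14.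

## Further compounds

F1 | step 6 | (3aR,4S,6R,6aR)-4-[(naphthalen-2-yl)methoxy]-6-(propan-2-yl)-3a-(prop-2-en-1-yl)-6-[(trimethylsilyl)oxy]hexahydro-1H-cyclopenta[c]furan-1-one | c1ccc2cc(CO[C@H]3C[C@@](O[Si](C)(C)C)(C(C)C)[C@@H]4C(=O)OC[C@@]43CC=C)ccc2c1
F2 | step 6 | (3aR,4S,6R,6aR)-4-hydroxy-6-(propan-2-yl)-3a-(prop-2-en-1-yl)-6-[(trimethylsilyl)oxy]hexahydro-1H-cyclopenta[c]furan-1-one | O[C@H]1C[C@@](O[Si](C)(C)C)(C(C)C)[C@@H]2C(=O)OC[C@@]21CC=C
F3 | step 6 | (3aR,6R,6aR)-6-(propan-2-yl)-3a-(prop-2-en-1-yl)-6-[(trimethylsilyl)oxy]tetrahydro-1H-cyclopenta[c]furan-1,4(5H)-dione | O=C1C[C@@](O[Si](C)(C)C)(C(C)C)[C@@H]2C(=O)OC[C@@]21CC=C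
F4 | step 6 | (3aR,4R,6R,6aR)-4-hydroxy-6-(propan-2-yl)-3a-(prop-2-en-1-yl)-6-[(trimethylsilyl)oxy]hexahydro-1H-cyclopenta[c]furan-1-one | O[C@@H]1C[C@@](O[Si](C)(C)C)(C(C)C)[C@@H]2C(=O)OC[C@@]21CC=C
F5 | step 4 | (1S,5S,6R)-6-[(naphthalen-2-yl)methoxy]-5-(prop-2-en-1-yl)-3-oxabicyclo[3.1.0]hexan-2-one | C1OC(=O)[C@@H]2[C@@H](OCc3ccc4ccccc4c3)[C@]12CC=C
F6 | step 9 | (1R,2S,3R,5R)-2-formyl-N-methoxy-N-methyl-3-[(naphthalen-2-yl)methoxy]-5-(propan-2-yl)-2-(prop-2-en-1-yl)-5-[(trimethylsilyl)oxy]cyclopentane-1-carboxamide | c1ccc2cc(CO[C@@H]3C[C@@](O[Si](C)(C)C)(C(C)C)[C@H](C(=O)N(C)OC)[C@@]3(C=O)CC=C)ccc2c1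
F7 | step 9 | (1R,2R,3R,5R)-N-methoxy-N-methyl-2-{(E)-[2-(4-methylbenzenesulfonyl)hydrazinylidene]methyl}-3-[(naphthalen-2-yl)methoxy]-5-(propan-2-yl)-2-(prop-2-en-1-yl)-5-[(trimethylsilyl)oxy]cyclopentane-1-carboxamide | c1ccc2cc(CO[C@@H]3C[C@@](O[Si](C)(C)C)(C(C)C)[C@H](C(=O)N(C)OC)[C@@]3(/C=N/NS(=O)(=O)c4ccc(C)cc4)CC=C)ccc2c1
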